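**Retrosynthetic overview**

1. Feature (ring A: C1 CO2H, C2 OMe, C3 side chain, C6 OAr; ring B: C1′ ether O, C2′ OH, C4′ Me, C6′ enone): carboxyl carbon C1 lies between methoxy carbon C2 and aryloxy carbon C6. This is the pattern left when a nucleophile adds to the far end and an electrophile to the near end of a 3-methoxyaryne spanning C1–C6.
2. Key disconnection: the C6–O(ring B) and C1–CO2H bonds are cut together, back to a C1/C6 silyl triflate aryne precursor, a ring B caesium phenoxide with its formyl group masked as a dioxolane, and carbon dioxide.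
3. Aryne precursor: from 4-hydroxy-2-methoxybenzaldehyde by carbamoylation, Brown methallylboration (sets the only stereocentre, S), silylation, hydrogenation, ortho-metalation/C-silylation between the two oxygens, and carbamate-to-triflate exchange.
4. Ring B phenol: from 2-methoxy-4-methylphenol by ortho-formylation, demethylation, selective 3-O-allylation and acetalisation.
5. End game: allyl ester, release of carbinol and aldehyde, acetylation, Wittig olefination, double deallylation. No ring is constructed; both benzene rings are bought in and joined in the key step.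

Key step: step 11

Remark on the chemistry: (−)-Ipc2BOMe is the reagent made from (+)-α-pinene; its methallylborane is taken to add to the Si face of the aryl aldehyde as it does with benzaldehyde, which corresponds to the (S) carbinol.

**Route**

Step 1
Reactants: 1 4-hydroxy-2-methoxybenzaldehyde
Product: 2 4-formyl-3-methoxyphenyl N-isopropylcarbamate
Conditions: i-PrNCO, Et3N (cat.), CH2Cl2, rt
Reagents that add atoms: isopropyl isocyanate, CC(C)N=C=O
Why: Amine-catalysed addition of the acidic phenol O–H across the isocyanate (carbamoylation) should be clean and installs a removable ortho-directing group.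

Step 2
Reactants: 2 4-formyl-3-methoxyphenyl N-isopropylcarbamate; 3 2-methylallylmagnesium chloride
Product: 5 4-[(1S)-1-hydroxy-3-methylbut-3-en-1-yl]-3-methoxyphenyl N-isopropylcarbamate, via diisopinocampheylborinate 4 (not isolated)
Conditions: (−)-Ipc2BOMe (1.3 equiv), 3 (1.25 equiv), Et2O, −78 °C to rt; then 2, −78 °C; pH 7 phosphate buffer, MeOH, 30% H2O2, 0 °C to rt
Reagents that add atoms: none
Why: Brown asymmetric methallylboration, in which the B-methallyldiisopinocampheylborane made in the flask transfers the methallyl group through a closed chair transition state to the Si face of the aryl aldehyde to set the (S) carbinol, and the buffered peroxide work-up spares the base-labile N–H carbamate.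

Step 3
Reactants: 5 4-[(1S)-1-hydroxy-3-methylbut-3-en-1-yl]-3-methoxyphenyl N-isopropylcarbamate
Product: 6 4-[(1S)-1-(tert-butyldimethylsilyloxy)-3-methylbut-3-en-1-yl]-3-methoxyphenyl N-isopropylcarbamate
Conditions: TBSCl, imidazole, DMF, rt
Reagents that add atoms: tert-butyldimethylsilyl chloride, CC(C)(C)[Si](C)(C)Cl
Why: Imidazole-promoted O-silylation of the secondary alcohol takes place at oxygen only, so the stereocentre is untouched and the carbamate N–H is left alone.

Step 4
Reactants: 6 4-[(1S)-1-(tert-butyldimethylsilyloxy)-3-methylbut-3-en-1-yl]-3-methoxyphenyl N-isopropylcarbamate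
Product: 7 4-[(1S)-1-(tert-butyldimethylsilyloxy)-3-methylbutyl]-3-methoxyphenyl N-isopropylcarbamate
Conditions: H2 (1 atm), 5% Pt/C, EtOAc, rt
Reagents that add atoms: none
Why: Heterogeneous hydrogenation of the 1,1-disubstituted alkene creates no new stereocentre, and platinum with the carbinol already silylated should avoid benzylic C–O hydrogenolysis.

Step 5
Reactants: 7 4-[(1S)-1-(tert-butyldimethylsilyloxy)-3-methylbutyl]-3-methoxyphenyl N-isopropylcarbamate
Product: 11 4-[(1S)-1-(tert-butyldimethylsilyloxy)-3-methylbutyl]-3-methoxy-2-(trimethylsilyl)phenyl N-isopropylcarbamate, via N-silylcarbamate 8 (not isolated), via aryllithium 9 (not isolated), via N-silyl arylsilane 10 (not isolated)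
Conditions: TBSOTf, TMEDA, Et2O, 0 °C to rt; n-BuLi, TMEDA, −78 °C; TMSCl, −78 °C to rt; aq NaHSO4
Reagents that add atoms: chlorotrimethylsilane, C[Si](C)(C)Cl
Why: Directed ortho-metalation, in which the N-silylated carbamate and the methoxy group together direct n-BuLi/TMEDA to the one ring C–H flanked by both oxygens, TMSCl traps the aryllithium at −78 °C before an anionic Fries shift, and the acidic work-up removes the N-silyl group.

Step 6
Reactants: 11 4-[(1S)-1-(tert-butyldimethylsilyloxy)-3-methylbutyl]-3-methoxy-2-(trimethylsilyl)phenyl N-isopropylcarbamate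
Product: 13 4-[(1S)-1-(tert-butyldimethylsilyloxy)-3-methylbutyl]-3-methoxy-2-(trimethylsilyl)phenyl trifluoromethanesulfonate, via silylphenol 12 (not isolated)
Conditions: DBU, Et2NH, MeCN, 40 °C; then PhNTf2, rt
Reagents that add atoms: N-phenylbis(trifluoromethanesulfonimide), O=S(=O)(N(c1ccccc1)S(=O)(=O)C(F)(F)F)C(F)(F)F
Why: E1cB cleavage of the N–H carbamate by DBU (the isocyanate is scavenged by diethylamine) frees the hindered phenoxide, which PhNTf2 triflates in the same pot under non-acidic, fluoride-free conditions that keep the aryl–silicon bond and the silyl ether.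

Step 7
Reactants: 14 2-methoxy-4-methylphenol
Product: 15 2-hydroxy-3-methoxy-5-methylbenzaldehyde
Conditions: (CH2O)n, MgCl2, Et3N, MeCN, reflux; 1 M HCl
Reagents that add atoms: paraformaldehyde (formaldehyde unit), C=O
Why: Casnati–Skattebøl ortho-formylation, in which the magnesium phenoxide delivers formaldehyde to the single free ortho position and a second formaldehyde oxidises the hydroxymethyl intermediate to the aldehyde.

Step 8
Reactants: 15 2-hydroxy-3-methoxy-5-methylbenzaldehyde
Product: 16 2,3-dihydroxy-5-methylbenzaldehyde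
Conditions: BBr3, CH2Cl2, −78 °C to rt; H2O
Reagents that add atoms: none
Why: Lewis-acid demethylation of the aryl methyl ether (bromide attacks the O-methyl group of the boron-complexed ether by SN2), and the aldehyde is returned on hydrolysis.

Step 9
Reactants: 16 2,3-dihydroxy-5-methylbenzaldehyde
Product: 18 3-(allyloxy)-2-hydroxy-5-methylbenzaldehyde, via disodium catecholate 17 (not isolated)
Conditions: NaH (2.2 equiv), DMSO, rt; allyl bromide (1.0 equiv), rt; dilute HCl
Reagents that add atoms: allyl bromide, C=CCBr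
Why: Williamson O-alkylation of the dianion is regioselective because the 2-oxide is conjugated with and chelated to the formyl group and is the weaker nucleophile, so one equivalent of allyl bromide should go to the 3-oxide.

Step 10
Reactants: 18 3-(allyloxy)-2-hydroxy-5-methylbenzaldehyde
Product: 19 2-(allyloxy)-6-(1,3-dioxolan-2-yl)-4-methylphenol
Conditions: ethylene glycol, TsOH·H2O (cat.), toluene, reflux, Dean–Stark; Et3N quench
Reagents that add atoms: ethylene glycol, OCCO
Why: Acid-catalysed acetalisation driven by azeotropic removal of water masks the formyl group as a base- and fluoride-stable dioxolane and leaves the phenol free, at a temperature well below that of an aromatic Claisen rearrangement.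

Step 11
Reactants: 13 4-[(1S)-1-(tert-butyldimethylsilyloxy)-3-methylbutyl]-3-methoxy-2-(trimethylsilyl)phenyl trifluoromethanesulfonate; 19 2-(allyloxy)-6-(1,3-dioxolan-2-yl)-4-methylphenol; 20 carbon dioxide
Product: 24 6-[2-(allyloxy)-6-(1,3-dioxolan-2-yl)-4-methylphenoxy]-3-[(1S)-1-(tert-butyldimethylsilyloxy)-3-methylbutyl]-2-methoxybenzoic acid, via caesium phenoxide 21 (not isolated), via aryne 22 (not isolated), via arylcaesium 23 (not isolated)
Conditions: 19 (1.8 equiv), CsOH·H2O, MeOH, then toluene azeotrope to dry 21; CsF, 18-crown-6, CO2 (1 atm), THF, 13 added over 2 h, 0 °C to rt; aq NaH2PO4 (pH 5)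
Reagents that add atoms: none
Why: Proposed new method: fluoride attacks the trimethylsilyl group of 13 and triflate leaves to give aryne 22, caesium phenoxide 21 adds to C6 to put the negative charge on C1 (arylcaesium 23, flanked by the C2 methoxy and the new C6 aryloxy group), and 23 adds to carbon dioxide, so that the C6–O and C1–CO2 bonds form in one operation. The closest known reactions are the three-component couplings of arynes with amines or imines and carbon dioxide (fluoride/crown ether in THF under 1 atm CO2) and the fluoride-mediated O-arylation of hindered phenols by silylaryl triflates; the use of a phenoxide as the nucleophile in the carboxylative coupling is the untested part. No ring is closed and no stereocentre is created, the (S) silyloxy carbinol being a spectator that meets neither acid nor a benzylic anion. The step needs regioselectivity in the phenoxide addition, and this comes from the σ-withdrawing C2 methoxy group, which distorts the aryne so that nucleophiles enter at the remote carbon C6, helped by the lower steric demand at that end. It also needs carboxylation to outrun protonation of 23, which is why the phenoxide is preformed and dried (no O–H), THF replaces acetonitrile and carbon dioxide is present from the start, while the dioxolane removes the only internal electrophile on ring B (a free formyl group would close a xanthenol). The phenoxide is used in excess because part of it rests as the carbonate under carbon dioxide and because the hindered product carboxylate must not compete for the aryne.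

Step 12
Reactants: 24 6-[2-(allyloxy)-6-(1,3-dioxolan-2-yl)-4-methylphenoxy]-3-[(1S)-1-(tert-butyldimethylsilyloxy)-3-methylbutyl]-2-methoxybenzoic acid
Product: 25 allyl 6-[2-(allyloxy)-6-(1,3-dioxolan-2-yl)-4-methylphenoxy]-3-[(1S)-1-(tert-butyldimethylsilyloxy)-3-methylbutyl]-2-methoxybenzoate
Conditions: allyl bromide, K2CO3, DMF, rt
Reagents that add atoms: allyl bromide, C=CCBr
Why: SN2 O-alkylation of the carboxylate is indifferent to the two ortho substituents that would block esterification at the carbonyl, and it gives an ester that can later be removed together with the allyl ether.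

Step 13
Reactants: 25 allyl 6-[2-(allyloxy)-6-(1,3-dioxolan-2-yl)-4-methylphenoxy]-3-[(1S)-1-(tert-butyldimethylsilyloxy)-3-methylbutyl]-2-methoxybenzoate
Product: 26 allyl 6-[2-(allyloxy)-6-formyl-4-methylphenoxy]-3-[(1S)-1-hydroxy-3-methylbutyl]-2-methoxybenzoate
Conditions: 48% aq HF, MeCN, 0 °C to rt
Reagents that add atoms: water, O
Why: Aqueous HF in acetonitrile cleaves the silyl ether by fluoride attack at silicon and, as a weak acid, should hydrolyse the electron-rich aryl dioxolane without ionising the benzylic C–O bond, so the (S) carbinol is released with its configuration intact.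

Step 14
Reactants: 26 allyl 6-[2-(allyloxy)-6-formyl-4-methylphenoxy]-3-[(1S)-1-hydroxy-3-methylbutyl]-2-methoxybenzoate
Product: 27 allyl 3-[(1S)-1-acetoxy-3-methylbutyl]-6-[2-(allyloxy)-6-formyl-4-methylphenoxy]-2-methoxybenzoate
Conditions: Ac2O, pyridine, DMAP (cat.), CH2Cl2, 0 °C to rt
Reagents that add atoms: acetic anhydride, CC(=O)OC(C)=O
Why: DMAP-catalysed O-acylation occurs at oxygen, so the benzylic stereocentre is retained, and the aldehyde and allyl groups are inert to it.

Step 15
Reactants: 27 allyl 3-[(1S)-1-acetoxy-3-methylbutyl]-6-[2-(allyloxy)-6-formyl-4-methylphenoxy]-2-methoxybenzoate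
Product: 28 allyl 3-[(1S)-1-acetoxy-3-methylbutyl]-6-{2-(allyloxy)-4-methyl-6-[(1E)-3-oxobut-1-en-1-yl]phenoxy}-2-methoxybenzoate
Conditions: Ph3P=CHC(O)CH3, toluene, 90 °C
Reagents that add atoms: 1-(triphenylphosphoranylidene)propan-2-one, CC(=O)C=P(c1ccccc1)(c1ccccc1)c1ccccc1
Why: Wittig olefination with a ketone-stabilised ylide should give the (E)-enone, and the weakly basic ylide leaves the acetate and the allyl ester alone.

Step 16
Reactants: 28 allyl 3-[(1S)-1-acetoxy-3-methylbutyl]-6-{2-(allyloxy)-4-methyl-6-[(1E)-3-oxobut-1-en-1-yl]phenoxy}-2-methoxybenzoate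
Product: 29 3-[(1S)-1-acetoxy-3-methylbutyl]-6-{2-hydroxy-4-methyl-6-[(1E)-3-oxobut-1-en-1-yl]phenoxy}-2-methoxybenzoic acid (CNP0281268.1)
Conditions: Pd(PPh3)4 (5 mol%), morpholine, THF, rt; dilute aq HCl to pH 3
Reagents that add atoms: none
Why: Tsuji–Trost deallylation, in which zerovalent palladium ionises both the allyl ester and the allyl aryl ether to π-allyl complexes that morpholine intercepts, should free the hindered acid and the phenol under neutral conditions that spare the benzylic acetate and the enone.

**Compound list**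

1 | 4-hydroxy-2-methoxybenzaldehyde | COc1cc(O)ccc1C=O | starting material
2 | 4-formyl-3-methoxyphenyl N-isopropylcarbamate | COc1cc(OC(=O)NC(C)C)ccc1C=O | intermediate
3 | 2-methylallylmagnesium chloride (THF solution) | C=C(C)C[Mg]Cl | starting material
4 | (1S)-1-[4-(isopropylcarbamoyloxy)-2-methoxyphenyl]-3-methylbut-3-en-1-yl diisopinocampheylborinate (formed in the flask) | COc1c([C@H](CC(C)=C)OB([C@@H]2C[C@@H]3C[C@@H](C3(C)C)[C@H]2C)[C@@H]2C[C@@H]3C[C@@H](C3(C)C)[C@H]2C)ccc(OC(=O)NC(C)C)c1 | intermediate
5 | 4-[(1S)-1-hydroxy-3-methylbut-3-en-1-yl]-3-methoxyphenyl N-isopropylcarbamate | COc1c([C@H](CC(C)=C)O)ccc(OC(=O)NC(C)C)c1 | intermediate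
6 | 4-[(1S)-1-(tert-butyldimethylsilyloxy)-3-methylbut-3-en-1-yl]-3-methoxyphenyl N-isopropylcarbamate | COc1c([C@H](CC(C)=C)O[Si](C)(C)C(C)(C)C)ccc(OC(=O)NC(C)C)c1 | intermediate
7 | 4-[(1S)-1-(tert-butyldimethylsilyloxy)-3-methylbutyl]-3-methoxyphenyl N-isopropylcarbamate | COc1c([C@H](CC(C)C)O[Si](C)(C)C(C)(C)C)ccc(OC(=O)NC(C)C)c1 | intermediate
8 | N-(tert-butyldimethylsilyl) derivative of 7 (formed in the flask) | COc1c([C@H](CC(C)C)O[Si](C)(C)C(C)(C)C)ccc(OC(=O)N(C(C)C)[Si](C)(C)C(C)(C)C)c1 | intermediate
9 | 2-lithio derivative of 8, lithium on the ring carbon between the methoxy and carbamate oxygens (formed in the flask) | COc1c([C@H](CC(C)C)O[Si](C)(C)C(C)(C)C)ccc(OC(=O)N(C(C)C)[Si](C)(C)C(C)(C)C)c1[Li] | intermediate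
10 | N-(tert-butyldimethylsilyl) derivative of 11 (formed in the flask) | COc1c([C@H](CC(C)C)O[Si](C)(C)C(C)(C)C)ccc(OC(=O)N(C(C)C)[Si](C)(C)C(C)(C)C)c1[Si](C)(C)C | intermediate
11 | 4-[(1S)-1-(tert-butyldimethylsilyloxy)-3-methylbutyl]-3-methoxy-2-(trimethylsilyl)phenyl N-isopropylcarbamate | COc1c([C@H](CC(C)C)O[Si](C)(C)C(C)(C)C)ccc(OC(=O)NC(C)C)c1[Si](C)(C)C | intermediate
12 | 4-[(1S)-1-(tert-butyldimethylsilyloxy)-3-methylbutyl]-3-methoxy-2-(trimethylsilyl)phenol (formed in the flask) | COc1c([C@H](CC(C)C)O[Si](C)(C)C(C)(C)C)ccc(O)c1[Si](C)(C)C | intermediate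
13 | 4-[(1S)-1-(tert-butyldimethylsilyloxy)-3-methylbutyl]-3-methoxy-2-(trimethylsilyl)phenyl trifluoromethanesulfonate | COc1c([C@H](CC(C)C)O[Si](C)(C)C(C)(C)C)ccc(OS(=O)(=O)C(F)(F)F)c1[Si](C)(C)C | intermediate
14 | 2-methoxy-4-methylphenol | COc1cc(C)ccc1O | starting material
15 | 2-hydroxy-3-methoxy-5-methylbenzaldehyde | COc1cc(C)cc(C=O)c1O | intermediate
16 | 2,3-dihydroxy-5-methylbenzaldehyde | Oc1cc(C)cc(C=O)c1O | intermediate
17 | disodium 3-formyl-5-methylbenzene-1,2-diolate (formed in the flask) | [Na+].[Na+].[O-]c1cc(C)cc(C=O)c1[O-] | intermediate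
18 | 3-(allyloxy)-2-hydroxy-5-methylbenzaldehyde | C=CCOc1cc(C)cc(C=O)c1O | intermediate
19 | 2-(allyloxy)-6-(1,3-dioxolan-2-yl)-4-methylphenol | Oc1c(OCC=C)cc(C)cc1C1OCCO1 | intermediate
20 | carbon dioxide | O=C=O | starting material
21 | caesium 2-(allyloxy)-6-(1,3-dioxolan-2-yl)-4-methylphenoxide (formed in the flask) | [Cs+].[O-]c1c(OCC=C)cc(C)cc1C1OCCO1 | intermediate
22 | 4-[(1S)-1-(tert-butyldimethylsilyloxy)-3-methylbutyl]-3-methoxy-1,2-didehydrobenzene, the C1–C6 aryne (formed in the flask) | COC1=C([C@H](CC(C)C)O[Si](C)(C)C(C)(C)C)C=CC#C1 | intermediate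
23 | {6-[2-(allyloxy)-6-(1,3-dioxolan-2-yl)-4-methylphenoxy]-3-[(1S)-1-(tert-butyldimethylsilyloxy)-3-methylbutyl]-2-methoxyphenyl}caesium (formed in the flask) | COc1c([C@H](CC(C)C)O[Si](C)(C)C(C)(C)C)ccc(Oc2c(OCC=C)cc(C)cc2C3OCCO3)c1[Cs] | intermediate
24 | 6-[2-(allyloxy)-6-(1,3-dioxolan-2-yl)-4-methylphenoxy]-3-[(1S)-1-(tert-butyldimethylsilyloxy)-3-methylbutyl]-2-methoxybenzoic acid | COc1c([C@H](CC(C)C)O[Si](C)(C)C(C)(C)C)ccc(Oc2c(OCC=C)cc(C)cc2C3OCCO3)c1C(=O)O | intermediate
25 | allyl 6-[2-(allyloxy)-6-(1,3-dioxolan-2-yl)-4-methylphenoxy]-3-[(1S)-1-(tert-butyldimethylsilyloxy)-3-methylbutyl]-2-methoxybenzoate | COc1c([C@H](CC(C)C)O[Si](C)(C)C(C)(C)C)ccc(Oc2c(OCC=C)cc(C)cc2C3OCCO3)c1C(=O)OCC=C | intermediate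
26 | allyl 6-[2-(allyloxy)-6-formyl-4-methylphenoxy]-3-[(1S)-1-hydroxy-3-methylbutyl]-2-methoxybenzoate | COc1c([C@H](CC(C)C)O)ccc(Oc2c(OCC=C)cc(C)cc2C=O)c1C(=O)OCC=C | intermediate
27 | allyl 3-[(1S)-1-acetoxy-3-methylbutyl]-6-[2-(allyloxy)-6-formyl-4-methylphenoxy]-2-methoxybenzoate | COc1c([C@H](CC(C)C)OC(C)=O)ccc(Oc2c(OCC=C)cc(C)cc2C=O)c1C(=O)OCC=C | intermediate
28 | allyl 3-[(1S)-1-acetoxy-3-methylbutyl]-6-{2-(allyloxy)-4-methyl-6-[(1E)-3-oxobut-1-en-1-yl]phenoxy}-2-methoxybenzoate | COc1c([C@H](CC(C)C)OC(C)=O)ccc(Oc2c(OCC=C)cc(C)cc2/C=C/C(C)=O)c1C(=O)OCC=C | intermediate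
29 | 3-[(1S)-1-acetoxy-3-methylbutyl]-6-{2-hydroxy-4-methyl-6-[(1E)-3-oxobut-1-en-1-yl]phenoxy}-2-methoxybenzoic acid | COc1c([C@H](CC(C)C)OC(C)=O)ccc(Oc2c(O)cc(C)cc2/C=C/C(C)=O)c1C(=O)O | target

**Step count**

Total: 16 steps. Longest linear sequence: 12 steps (steps 1–6 and 11–16); the ring B branch (steps 7–10) joins at step 11.

**Steps most likely to fail**

Step 11 (key step). The arylcaesium may be protonated before it meets carbon dioxide, giving the ether without the carboxyl group. The phenoxide may rest largely as its carbonate, so that the aryne is consumed by fluoride, by the product carboxylate or by self-reaction. The silyl ether may be partly lost to fluoride. The fallback separates the two bond formations with known reactions and sets out from 13 and 19. Fluoride-mediated O-arylation of the free phenol 19 by 13 (CsF, MeCN, rt, no carbon dioxide) should give, with the same distal regiochemistry, 2-[3-(allyloxy)-2-{4-[(1S)-1-(tert-butyldimethylsilyloxy)-3-methylbutyl]-3-methoxyphenoxy}-5-methylphenyl]-1,3-dioxolane F1, which has hydrogen at C1. Directed ortho-lithiation at C1, the only ring position flanked by two ether oxygens (sec-BuLi, TMEDA, THF, −78 °C), gives the C1 aryllithium F2. A carbon dioxide quench returns the route to acid 24.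

Step 5. Metalation may take another course: removal of the benzylic hydrogen next to the silyloxy group with migration of silicon from oxygen to carbon, lithiation at the open position ortho to the carbamate, or an anionic Fries shift on warming. The fallback sets out from 7 and changes both the directing group and the way the anion is trapped. The carbamate is cleaved (DBU, Et2NH, MeCN, 40 °C) to 4-[(1S)-1-(tert-butyldimethylsilyloxy)-3-methylbutyl]-3-methoxyphenol F3. This is converted (NaH, ClC(O)NEt2, THF) into 4-[(1S)-1-(tert-butyldimethylsilyloxy)-3-methylbutyl]-3-methoxyphenyl N,N-diethylcarbamate F4. Metalation under in situ quench conditions (LiTMP with TMSCl already present, THF, −78 °C) silylates the most acidic ring position as the anion forms, giving 4-[(1S)-1-(tert-butyldimethylsilyloxy)-3-methylbutyl]-3-methoxy-2-(trimethylsilyl)phenyl N,N-diethylcarbamate F5. Reductive cleavage of the carbamate with Cp2Zr(H)Cl (THF, rt) returns the route to silylphenol 12, which is triflated with PhNTf2 and DBU to 13.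

Step 13. The single acidic operation may stall at the acetal, or the acid may ionise the electron-rich benzylic carbinol (para to the aryloxy group, ortho to the methoxy group), with erosion of configuration or elimination. The fallback sets out from 25 and unmasks the two groups separately with orthogonal reagents. Buffered fluoride (TBAF, AcOH, THF, 0 °C to rt) gives allyl 6-[2-(allyloxy)-6-(1,3-dioxolan-2-yl)-4-methylphenoxy]-3-[(1S)-1-hydroxy-3-methylbutyl]-2-methoxybenzoate F6. Acetylation (Ac2O, pyridine, DMAP) gives allyl 3-[(1S)-1-acetoxy-3-methylbutyl]-6-[2-(allyloxy)-6-(1,3-dioxolan-2-yl)-4-methylphenoxy]-2-methoxybenzoate F7. Mild hydrolysis of the dioxolane (PPTS, wet acetone, 40 °C), now with the carbinol protected as its acetate, returns the route to 27.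

**Further compounds**

F1 | step 11 | 2-[3-(allyloxy)-2-{4-[(1S)-1-(tert-butyldimethylsilyloxy)-3-methylbutyl]-3-methoxyphenoxy}-5-methylphenyl]-1,3-dioxolane | COc1c([C@H](CC(C)C)O[Si](C)(C)C(C)(C)C)ccc(Oc2c(OCC=C)cc(C)cc2C3OCCO3)c1
F2 | step 11 | C1 aryllithium of F1 (lithium between the methoxy and aryloxy groups of ring A) | COc1c([C@H](CC(C)C)O[Si](C)(C)C(C)(C)C)ccc(Oc2c(OCC=C)cc(C)cc2C3OCCO3)c1[Li]
F3 | step 5 | 4-[(1S)-1-(tert-butyldimethylsilyloxy)-3-methylbutyl]-3-methoxyphenol | COc1c([C@H](CC(C)C)O[Si](C)(C)C(C)(C)C)ccc(O)c1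
F4 | step 5 | 4-[(1S)-1-(tert-butyldimethylsilyloxy)-3-methylbutyl]-3-methoxyphenyl N,N-diethylcarbamate | COc1c([C@H](CC(C)C)O[Si](C)(C)C(C)(C)C)ccc(OC(=O)N(CC)CC)c1
F5 | step 5 | 4-[(1S)-1-(tert-butyldimethylsilyloxy)-3-methylbutyl]-3-methoxy-2-(trimethylsilyl)phenyl N,N-diethylcarbamate | COc1c([C@H](CC(C)C)O[Si](C)(C)C(C)(C)C)ccc(OC(=O)N(CC)CC)c1[Si](C)(C)C
F6 | step 13 | allyl 6-[2-(allyloxy)-6-(1,3-dioxolan-2-yl)-4-methylphenoxy]-3-[(1S)-1-hydroxy-3-methylbutyl]-2-methoxybenzoate | COc1c([C@H](CC(C)C)O)ccc(Oc2c(OCC=C)cc(C)cc2C3OCCO3)c1C(=O)OCC=C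
F7 | step 13 | allyl 3-[(1S)-1-acetoxy-3-methylbutyl]-6-[2-(allyloxy)-6-(1,3-dioxolan-2-yl)-4-methylphenoxy]-2-methoxybenzoate | COc1c([C@H](CC(C)C)OC(C)=O)ccc(Oc2c(OCC=C)cc(C)cc2C3OCCO3)c1C(=O)OCC=C
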